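**Retrosynthetic overview**

1. Feature used: the ene-dione ring is a 2-prenylhydroquinone dearomatised at its prenyl carbon. That quaternary carbon (C9a, fluorene-type numbering) is bonded to the benzylic CH (C9), which carries the hydroquinone ring and belongs to the methylcyclohexene ring C9a–C4a–C12H2–C11(Me)=C10H–C9.
2. Last bond, five-membered ring: C4a–C4b, by oxidising ring B to its quinone and letting the ring-A dienol ether carbon add to it.
3. Key bond, methylcyclohexene ring: C9a–C9, by chiral Brønsted acid catalysed ortho-alkylative dearomatisation of the 2-prenyl-4-methoxyphenol (ring A) with the Z-allylic, benzylic cation of its side chain. C9 and C9a are both set here.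
4. Precursor: C12–C11 by Negishi coupling of a ring-A benzylzinc with a (Z)-vinyl iodide made by directed trans-hydroalumination/iodination of an aryl propynyl carbinol. Both arenes come from 5-hydroxy-2-methoxybenzaldehyde.
5. Ring order: two purchased benzene rings, then the methylcyclohexene ring (step 12), then the five-membered ring (step 13), which also turns ring A into the ene-dione.

Key step: step 12

Remark 1: ring B is carried with the oxygen next to the carbinol as its methyl ether and the other oxygen free, because a free ortho-hydroxyl would let the ionised side chain (a vinylogous o-quinone methide) close to a 2H-chromene; the O-methyl analogue gives the same benzylic electrophile as an anisyl-stabilised cation, and either p-methoxyphenol isomer is oxidised to the same quinone.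

Remark 2: the sense of induction in step 12 cannot be assigned in advance; the catalyst enantiomer to be used is the one that gives (8R,8aS)-22.

**Route**

Step 1
Reactants: 1 5-hydroxy-2-methoxybenzaldehyde
Product: 2 2-methoxy-5-(methoxymethoxy)benzaldehyde
Conditions: MOMCl, i-Pr2NEt, CH2Cl2, 0 °C → rt
Reagents that add atoms: chloromethyl methyl ether, COCCl
Why: O-alkylation of the only hydroxyl gives the methoxymethyl ether, which acts as the second ortho-directing group in step 2.

Step 2
Reactants: 2 2-methoxy-5-(methoxymethoxy)benzaldehyde; 3 prenyl bromide (1-bromo-3-methylbut-2-ene)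
Product: 7 6-methoxy-3-(methoxymethoxy)-2-(3-methylbut-2-en-1-yl)benzaldehyde, via lithium α-amino alkoxide 4 (not isolated), via C6-lithiated amino alkoxide 5 (not isolated), via prenylated amino alkoxide 6 (not isolated)
Conditions: LiN(Me)CH2CH2NMe2 (from the diamine and n-BuLi), THF, −20 °C; n-BuLi, −20 °C; CuBr·SMe2 (cat.), 3, −78 → 0 °C; aq. NH4Cl
Reagents that add atoms: none
Why: in situ protection of the aldehyde as an α-amino alkoxide and directed ortho-metalation should lithiate the one position lying between both directing groups, and copper-assisted SN2 allylation with the primary bromide should give the linear prenyl group before work-up releases the aldehyde.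

Step 3
Reactants: 7 6-methoxy-3-(methoxymethoxy)-2-(3-methylbut-2-en-1-yl)benzaldehyde
Product: 8 3-hydroxy-6-methoxy-2-(3-methylbut-2-en-1-yl)benzaldehyde
Conditions: HCl (0.3 M in MeOH), rt; aqueous work-up
Reagents that add atoms: none
Why: acid-catalysed acetal exchange with methanol removes the MOM group, and dilute acid at room temperature is not expected to cyclise the o-prenylphenol to a chroman.

Step 4
Reactants: 8 3-hydroxy-6-methoxy-2-(3-methylbut-2-en-1-yl)benzaldehyde
Product: 9 3-[(tert-butyldimethylsilyl)oxy]-6-methoxy-2-(3-methylbut-2-en-1-yl)benzaldehyde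
Conditions: TBSCl, imidazole, DMF, rt
Reagents that add atoms: tert-butyldimethylsilyl chloride, CC(C)(C)[Si](C)(C)Cl
Why: silylation gives a phenol ether that survives the organozinc chemistry and is removed at the end by fluoride instead of acid.

Step 5
Reactants: 9 3-[(tert-butyldimethylsilyl)oxy]-6-methoxy-2-(3-methylbut-2-en-1-yl)benzaldehyde
Product: 10 {3-[(tert-butyldimethylsilyl)oxy]-6-methoxy-2-(3-methylbut-2-en-1-yl)phenyl}methanol
Conditions: NaBH4, EtOH–THF, 0 °C
Reagents that add atoms: none
Why: hydride reduction of the aldehyde leaves the aryl silyl ether and the alkene untouched at 0 °C.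

Step 6
Reactants: 10 {3-[(tert-butyldimethylsilyl)oxy]-6-methoxy-2-(3-methylbut-2-en-1-yl)phenyl}methanol
Product: 12 tert-butyl[3-(chloromethyl)-4-methoxy-2-(3-methylbut-2-en-1-yl)phenoxy]dimethylsilane, via benzylic mesylate 11 (not isolated)
Conditions: MsCl, Et3N, CH2Cl2, 0 °C; then LiCl, THF, rt
Reagents that add atoms: lithium chloride, [Li+].[Cl-]
Why: sulfonylation followed by SN2 displacement with chloride converts the electron-rich benzylic alcohol into the chloride needed for zinc insertion under non-acidic conditions.

Step 7
Reactants: 1 5-hydroxy-2-methoxybenzaldehyde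
Product: 13 2-methoxy-5-[(triisopropylsilyl)oxy]benzaldehyde
Conditions: TIPSCl, imidazole, DMF, rt
Reagents that add atoms: triisopropylsilyl chloride, CC(C)[Si](Cl)(C(C)C)C(C)C
Why: silylation with the bulkier TIPS group, which should withstand the aluminium hydride of step 9 and be cleaved together with the TBS group in step 11.

Step 8
Reactants: 13 2-methoxy-5-[(triisopropylsilyl)oxy]benzaldehyde; 14 1-propynylmagnesium bromide
Product: 15 1-{2-methoxy-5-[(triisopropylsilyl)oxy]phenyl}but-2-yn-1-ol (racemic)
Conditions: THF, −78 → 0 °C; aq. NH4Cl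
Reagents that add atoms: none
Why: 1,2-addition of the alkynyl Grignard reagent to the aldehyde; the carbinol centre is left racemic because ionisation in step 12 destroys it.

Step 9
Reactants: 15 1-{2-methoxy-5-[(triisopropylsilyl)oxy]phenyl}but-2-yn-1-ol
Product: 17 (2Z)-3-iodo-1-{2-methoxy-5-[(triisopropylsilyl)oxy]phenyl}but-2-en-1-ol (racemic), via cyclic vinylalanate 16 (not isolated)
Conditions: Red-Al, THF, 0 °C → rt; EtOAc; I2, THF, −78 → 0 °C; aq. Rochelle salt/Na2S2O3
Reagents that add atoms: iodine, II
Why: hydroxyl-directed trans-hydroalumination places aluminium on the distal alkyne carbon cis to the carbinol in a five-membered alanate, and iodinolysis with retention gives the (Z)-γ-iodo allylic alcohol, which fixes the alkene geometry required for ring closure.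

Step 10
Reactants: 12 tert-butyl[3-(chloromethyl)-4-methoxy-2-(3-methylbut-2-en-1-yl)phenoxy]dimethylsilane; 17 (2Z)-3-iodo-1-{2-methoxy-5-[(triisopropylsilyl)oxy]phenyl}but-2-en-1-ol
Product: 19 (2Z)-4-{3-[(tert-butyldimethylsilyl)oxy]-6-methoxy-2-(3-methylbut-2-en-1-yl)phenyl}-1-{2-methoxy-5-[(triisopropylsilyl)oxy]phenyl}-3-methylbut-2-en-1-ol (carbinol racemic), via benzylzinc chloride 18 (not isolated)
Conditions: 12, Zn dust, LiCl, THF, rt; then 17, Pd(OAc)2 (2 mol%), SPhos (4 mol%), THF, rt
Reagents that add atoms: none
Why: zinc insertion into the benzylic chloride and Negishi coupling with the vinyl iodide proceed with retention of alkene geometry, and this catalyst system tolerates the free secondary hydroxyl when the zinc reagent is used in excess.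

Step 11
Reactants: 19 (2Z)-4-{3-[(tert-butyldimethylsilyl)oxy]-6-methoxy-2-(3-methylbut-2-en-1-yl)phenyl}-1-{2-methoxy-5-[(triisopropylsilyl)oxy]phenyl}-3-methylbut-2-en-1-ol
Product: 20 3-[(2Z)-4-hydroxy-4-(5-hydroxy-2-methoxyphenyl)-2-methylbut-2-en-1-yl]-4-methoxy-2-(3-methylbut-2-en-1-yl)phenol (carbinol racemic)
Conditions: TBAF, THF, 0 °C; pH 7 buffer
Reagents that add atoms: none
Why: fluoride cleaves both aryl silyl ethers under basic conditions that cannot ionise the acid-labile allylic, benzylic carbinol.

Step 12
Reactants: 20 3-[(2Z)-4-hydroxy-4-(5-hydroxy-2-methoxyphenyl)-2-methylbut-2-en-1-yl]-4-methoxy-2-(3-methylbut-2-en-1-yl)phenol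
Product: 22 (8R,8aS)-8-(5-hydroxy-2-methoxyphenyl)-4-methoxy-6-methyl-8a-(3-methylbut-2-en-1-yl)-8,8a-dihydronaphthalen-1(5H)-one, via anisyl allyl cation 21 (not isolated)
Conditions: 3,3′-bis(2,4,6-triisopropylphenyl)-BINOL N-triflylphosphoramide (5–10 mol%, the enantiomer that gives 8R,8aS), 5 Å MS, toluene (0.005 M), −60 → −30 °C; Et3N quench
Reagents that add atoms: none
Why: Proposed new method: the chiral acid ionises the racemic carbinol of 20 (both enantiomers converge on one achiral cation) to the anisyl-stabilised allyl cation 21, kept as a contact ion pair whose phosphoramide anion is hydrogen-bonded to the ring-A hydroxyl, and the prenyl-bearing ortho carbon of that phenol (the future C8a) attacks the benzylic terminus (the future C8) to give a 6,6-disubstituted cyclohexa-2,4-dienone that cannot rearomatise; the closest known reactions are chiral Brønsted acid catalysed intramolecular allylic substitutions through contact ion pairs (with a phenol oxygen as nucleophile) and phosphoric acid catalysed Friedel–Crafts dearomatisations of 1-substituted 2-naphthols by quinone-methide-type cations. The methylcyclohexene ring closes in a 6-(enolexo)-exo-trig mode with respect to the oxocarbenium (O-methyl quinone methide) form of the cation, and the Z-alkene set in step 9 is what holds the nucleophilic carbon within reach of the benzylic carbon. C8 and C8a are created together: their relative configuration (aryl cis to C1=O and trans to prenyl) should come from the compact transition state in which the anisyl ring lies over ring A and away from the prenyl group while the benzylic C–H points to the anion at the hydroxyl, and their absolute configuration from the face of the phenol that the 3,3′-aryl groups of the catalyst leave open. The step needs attack by the ortho carbon and not by the methoxy-bearing para carbon, which the anion bound at the neighbouring O–H should secure; it needs C- and not O-alkylation, which the substrate secures because the ring-A oxygen could only close an eight-membered ring, the para oxygen is a methyl ether and the ring-B ortho oxygen is capped so that no chromene can form; and it needs ring closure to outrun loss of a C5 proton to the conjugated diene, for which low temperature, a weakly basic anion and high dilution are used.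

Step 13
Reactants: 22 (8R,8aS)-8-(5-hydroxy-2-methoxyphenyl)-4-methoxy-6-methyl-8a-(3-methylbut-2-en-1-yl)-8,8a-dihydronaphthalen-1(5H)-one
Product: 25 (4aR,9R,9aS)-5,8-dihydroxy-11-methyl-9a-(3-methylbut-2-en-1-yl)-9,9a-dihydro-4aH-9,4a-prop[1]enofluorene-1,4-dione (CNP0166383.1), via quinone dienol ether 23 (not isolated), via bicyclic quinone 24 (not isolated)
Conditions: PhI(OAc)2 (1.05 equiv), MeCN–H2O 4:1, 0 °C; TFA (0.2 equiv), 0 °C → rt; PhI(OAc)2 (1.05 equiv); then L-ascorbic acid (aq.), EtOAc
Reagents that add atoms: water, O
Why: iodine(III) oxidation of the p-methoxyphenol gives quinone 23, to whose unsubstituted carbon next to the benzylic substituent the dienol ether carbon C4a adds from the only face it can reach (intramolecular Mukaiyama–Michael addition, with the geometry of a Friedel–Crafts closure to an indane), so that the C4a configuration follows from C8; water converts the methyl oxocarbenium into the C4 ketone, the second portion of oxidant gathers hydroquinone and uncyclised material as quinone 24, and ascorbic acid should reduce 24 to the hydroquinone without touching the ene-dione.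

**Compound list**

1 | 5-hydroxy-2-methoxybenzaldehyde | COc1ccc(O)cc1C=O | starting material
2 | 2-methoxy-5-(methoxymethoxy)benzaldehyde | COCOc1ccc(OC)c(C=O)c1 | intermediate
3 | prenyl bromide (1-bromo-3-methylbut-2-ene) | CC(C)=CCBr | starting material
4 | lithium α-amino alkoxide of 2 (aldehyde masked with N,N,N′-trimethylethylenediamide) | COCOc1ccc(OC)c(C(O[Li])N(C)CCN(C)C)c1 | intermediate
5 | C6-lithiated amino alkoxide | COCOc1ccc(OC)c(C(O[Li])N(C)CCN(C)C)c1[Li] | intermediate
6 | prenylated amino alkoxide | COCOc1ccc(OC)c(C(O[Li])N(C)CCN(C)C)c1CC=C(C)C | intermediate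
7 | 6-methoxy-3-(methoxymethoxy)-2-(3-methylbut-2-en-1-yl)benzaldehyde | COCOc1ccc(OC)c(C=O)c1CC=C(C)C | intermediate
8 | 3-hydroxy-6-methoxy-2-(3-methylbut-2-en-1-yl)benzaldehyde | CC(C)=CCc1c(O)ccc(OC)c1C=O | intermediate
9 | 3-[(tert-butyldimethylsilyl)oxy]-6-methoxy-2-(3-methylbut-2-en-1-yl)benzaldehyde | CC(C)=CCc1c(O[Si](C)(C)C(C)(C)C)ccc(OC)c1C=O | intermediate
10 | {3-[(tert-butyldimethylsilyl)oxy]-6-methoxy-2-(3-methylbut-2-en-1-yl)phenyl}methanol | CC(C)=CCc1c(O[Si](C)(C)C(C)(C)C)ccc(OC)c1CO | intermediate
11 | methanesulfonate of 10 (benzylic mesylate) | CC(C)=CCc1c(O[Si](C)(C)C(C)(C)C)ccc(OC)c1COS(C)(=O)=O | intermediate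
12 | tert-butyl[3-(chloromethyl)-4-methoxy-2-(3-methylbut-2-en-1-yl)phenoxy]dimethylsilane | CC(C)=CCc1c(O[Si](C)(C)C(C)(C)C)ccc(OC)c1CCl | intermediate
13 | 2-methoxy-5-[(triisopropylsilyl)oxy]benzaldehyde | COc1ccc(O[Si](C(C)C)(C(C)C)C(C)C)cc1C=O | intermediate
14 | 1-propynylmagnesium bromide | CC#C[Mg]Br | starting material
15 | 1-{2-methoxy-5-[(triisopropylsilyl)oxy]phenyl}but-2-yn-1-ol (racemic) | CC#CC(O)c1cc(O[Si](C(C)C)(C(C)C)C(C)C)ccc1OC | intermediate
16 | sodium cyclic alkoxy(vinyl)alanate from 15 (Al on the distal alkene carbon, cis to the carbinol) | CC1=CC(c2cc(O[Si](C(C)C)(C(C)C)C(C)C)ccc2OC)O[Al-]1(OCCOC)OCCOC.[Na+] | intermediate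
17 | (2Z)-3-iodo-1-{2-methoxy-5-[(triisopropylsilyl)oxy]phenyl}but-2-en-1-ol (racemic) | C/C(I)=C/C(O)c1cc(O[Si](C(C)C)(C(C)C)C(C)C)ccc1OC | intermediate
18 | {3-[(tert-butyldimethylsilyl)oxy]-6-methoxy-2-(3-methylbut-2-en-1-yl)benzyl}zinc chloride | CC(C)=CCc1c(O[Si](C)(C)C(C)(C)C)ccc(OC)c1C[Zn]Cl | intermediate
19 | (2Z)-4-{3-[(tert-butyldimethylsilyl)oxy]-6-methoxy-2-(3-methylbut-2-en-1-yl)phenyl}-1-{2-methoxy-5-[(triisopropylsilyl)oxy]phenyl}-3-methylbut-2-en-1-ol (carbinol racemic) | CC(C)=CCc1c(O[Si](C)(C)C(C)(C)C)ccc(OC)c1C/C(C)=C\C(O)c1cc(O[Si](C(C)C)(C(C)C)C(C)C)ccc1OC | intermediate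
20 | 3-[(2Z)-4-hydroxy-4-(5-hydroxy-2-methoxyphenyl)-2-methylbut-2-en-1-yl]-4-methoxy-2-(3-methylbut-2-en-1-yl)phenol (carbinol racemic) | CC(C)=CCc1c(O)ccc(OC)c1C/C(C)=C\C(O)c1cc(O)ccc1OC | intermediate
21 | (Z)-anisyl allyl cation from 20 (ion pair with the chiral phosphoramide anion) | CC(C)=CCc1c(O)ccc(OC)c1C/C(C)=C\[CH+]c1cc(O)ccc1OC | intermediate
22 | (8R,8aS)-8-(5-hydroxy-2-methoxyphenyl)-4-methoxy-6-methyl-8a-(3-methylbut-2-en-1-yl)-8,8a-dihydronaphthalen-1(5H)-one | CC(C)=CC[C@@]12C(=O)C=CC(OC)=C1CC(C)=C[C@@H]2c1cc(O)ccc1OC | intermediate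
23 | (8R,8aS)-8-(3,6-dioxocyclohexa-1,4-dien-1-yl)-4-methoxy-6-methyl-8a-(3-methylbut-2-en-1-yl)-8,8a-dihydronaphthalen-1(5H)-one | CC(C)=CC[C@@]12C(=O)C=CC(OC)=C1CC(C)=C[C@@H]2C1=CC(=O)C=CC1=O | intermediate
24 | (4aS,9R,9aS)-11-methyl-9a-(3-methylbut-2-en-1-yl)-9,9a-dihydro-4aH-9,4a-prop[1]enofluorene-1,4,5,8-tetrone (ring-B quinone of the target) | CC(C)=CC[C@@]12C(=O)C=CC(=O)[C@@]13CC(C)=C[C@@H]2C1=C3C(=O)C=CC1=O | intermediate
25 | (4aR,9R,9aS)-5,8-dihydroxy-11-methyl-9a-(3-methylbut-2-en-1-yl)-9,9a-dihydro-4aH-9,4a-prop[1]enofluorene-1,4-dione (CNP0166383.1) | CC(C)=CC[C@@]12C(=O)C=CC(=O)[C@@]13CC(C)=C[C@@H]2c1c(O)ccc(O)c13 | target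

**Step count and risks**

Total step count: 13. Longest linear sequence: 10 steps (steps 1–6 and 10–13).

Steps most likely to fail:

1. Step 12 (Proposed new method). The cation may lose a proton from the ring-A benzylic CH2 and end as the conjugated 1,4-diaryldiene. The phenol may instead be alkylated at its methoxy-bearing para carbon, giving the isomeric cross-conjugated dienone. The loose ion pair may also give poor facial discrimination. Fallback with known chemistry, setting out from 19: 1-chloro-N,N,2-trimethylprop-1-en-1-amine in CH2Cl2 at 0 °C converts the carbinol into the allylic chloride F1. TBAF in THF (−40 → 0 °C, high dilution) then removes both silyl groups, and the ring-A phenoxide closes the ring by intramolecular C-alkylation (alkylative dearomatisation of a phenoxide, Ar2-6 participation, by SN2 at the benzylic carbon or SN2′ from the tertiary allylic isomer). This gives the racemate, that is 22 together with its enantiomer, the (8S,8aR)-dienone F2. Preparative chromatography on a chiral stationary phase delivers (8R,8aS)-22, where the route is rejoined.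

2. Step 13. The approach of C4a to the quinone carbon is strained (a 5-endo-type closure), so the quinone may be consumed by water or by a second molecule before the ring closes. The neighbouring phenol may also trap the oxocarbenium as a cyclic ketal, or the dienol ether may be oxidised. Direct attack of C4a on the iodine(III)-activated phenol would form the same bond and is not a failure. Fallback, setting out from 22: aqueous oxalic acid in THF hydrolyses the dienol ether to the ene-dione F3 (epimerisable at C4a). PhI(OAc)2 in NaHCO3-buffered aqueous MeCN oxidises ring B to the quinone ene-dione F4. Catalytic Et3N in CH2Cl2 then forms the C4a enolate, which adds to the quinone in an intramolecular Michael addition. One further equivalent of PhI(OAc)2 collects the product as 24, where the route is rejoined before the ascorbic acid reduction.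

3. Step 2. Lithiation may occur at a position other than C6. The aryl nucleophile may attack the tertiary end of the allyl system (reverse prenylation), or undergo halogen–metal exchange with prenyl bromide and return 2. Fallback, setting out from 1: allyl bromide and K2CO3 in acetone give 5-(allyloxy)-2-methoxybenzaldehyde F5. Aromatic Claisen rearrangement (N,N-diethylaniline, 190 °C) is expected to favour the ortho position flanked by the formyl group, giving 2-allyl-3-hydroxy-6-methoxybenzaldehyde F6 after removal of the 4-allyl isomer. Olefin cross-metathesis with 2-methylbut-2-ene (second-generation ruthenium carbene catalyst, CH2Cl2, 40 °C) turns allyl into prenyl and gives 8, where the route is rejoined with steps 1–3 bypassed.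

Further compounds
F1 | step 12 | (2Z)-allylic chloride from 19: tert-butyl{3-[(2Z)-4-chloro-4-{2-methoxy-5-[(triisopropylsilyl)oxy]phenyl}-2-methylbut-2-en-1-yl]-4-methoxy-2-(3-methylbut-2-en-1-yl)phenoxy}dimethylsilane (racemic) | CC(C)=CCc1c(O[Si](C)(C)C(C)(C)C)ccc(OC)c1C/C(C)=C\C(Cl)c1cc(O[Si](C(C)C)(C(C)C)C(C)C)ccc1OC
F2 | step 12 | (8S,8aR)-8-(5-hydroxy-2-methoxyphenyl)-4-methoxy-6-methyl-8a-(3-methylbut-2-en-1-yl)-8,8a-dihydronaphthalen-1(5H)-one (enantiomer of 22, formed with it as the racemate) | CC(C)=CC[C@]12C(=O)C=CC(OC)=C1CC(C)=C[C@H]2c1cc(O)ccc1OC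
F3 | step 13 | (8R,8aS)-8-(5-hydroxy-2-methoxyphenyl)-6-methyl-8a-(3-methylbut-2-en-1-yl)-4a,5,8,8a-tetrahydronaphthalene-1,4-dione (C4a epimerisable) | CC(C)=CC[C@@]12C(=O)C=CC(=O)C1CC(C)=C[C@@H]2c1cc(O)ccc1OC
F4 | step 13 | (8R,8aS)-8-(3,6-dioxocyclohexa-1,4-dien-1-yl)-6-methyl-8a-(3-methylbut-2-en-1-yl)-4a,5,8,8a-tetrahydronaphthalene-1,4-dione (C4a epimerisable) | CC(C)=CC[C@@]12C(=O)C=CC(=O)C1CC(C)=C[C@@H]2C1=CC(=O)C=CC1=O
F5 | step 2 | 5-(allyloxy)-2-methoxybenzaldehyde | C=CCOc1ccc(OC)c(C=O)c1
F6 | step 2 | 2-allyl-3-hydroxy-6-methoxybenzaldehyde | C=CCc1c(O)ccc(OC)c1C=O
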